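# Proposed total synthesis of (5,7-dihydroxy-2,2-dimethyl-8-prenyl-2H-chromen-6-yl)(3-hydroxyphenyl)methanone (CNP0424359.0)

## Analysis of the target

The target is a 2,2-dimethyl-2H-chromene: a benzene ring (ring A: C4a, C5, C6, C7, C8, C8a) fused to a pyran ring (ring B: O1, C2, C3, C4). Ring A carries no hydrogen. Oxygen sits on C5, C7 and C8a, and three different carbon groups alternate with it: the pyran carbon C4 on C4a, a 3-hydroxybenzoyl group on C6 and a prenyl group on C8. There is no stereocenter, so the whole problem is one of regiochemistry on a fully substituted phloroglucinol core. The sensitive parts are the electron-rich ring, the prenyl and chromene double bonds, and the free C7 hydroxyl next to the prenyl group. Electrophiles and acids attack the alkenes, and acid can add the C7 hydroxyl to the prenyl double bond. The difficulty is to place three carbon substituents on defined positions between three oxygens and to tell the C5 and C7 oxygens apart long enough to build the ketone between them. The strategy rests on one feature: C6 bears the carbonyl and its neighbour C7 bears oxygen, so the C6–C(=O) bond and the C7–O bond are vicinal. A single carboxylic acid can deliver both to a C6–C7 aryne, and the oxygen on the other neighbour, C5, decides which end receives which.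

## Retrosynthetic reasoning

**22 to 21.** The last operation cuts only two O–CH2 acetal bonds. The methoxymethyl (MOM) group is chosen for both phenols because it survives fluoride, hydroxide and organolithium reagents. On O5 it also directs the metalation and the aryne addition.

**21 to 16 and 19 (through aryne 20).** The C6–C(=O) bond and the C7–O bond are cut together. A Friedel–Crafts or Fries acylation would make only the C–C bond and would need Lewis acid, which the two alkenes would not tolerate. The aryne insertion makes the ketone and frees O7 in one operation under basic, aprotic conditions. It also joins two fragments of similar size late in the route. The forward step has to send the carboxylate oxygen to C7 and the acyl group to C6; the O5 acetal on the neighbouring carbon provides that bias.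

**19 to 17.** The phenol of the acid fragment is masked as its MOM ether, because a free phenoxide would itself add to the aryne.

**16 to 14, 11 and 10.** The C6–Si bond and the O7–S bond are cut. C6 is the only aromatic C–H of 10 and lies between two oxygens, so a carbamate on O7 together with the O5 acetal directs lithiation there. The same carbamate is later removed by base and replaced by the triflate. Electrophilic bromination followed by silyl migration would be one operation shorter, but it exposes an ortho-prenylphenol and two electron-rich alkenes to a bromonium source. The metalation route avoids that, and the bromination route is kept as a fallback.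

**10 to 8.** The C6–CO2Me bond is cut. The ester is a traceless blocking group: it occupies C6 while the prenyl group and ring B are installed, and it differentiates the three hydroxyls by hydrogen bonding. It is then removed by saponification and decarboxylation.

**8 to 6.** Ring B is opened at O1–C2 and C4–C4a, which leads back to an aryl 1,1-dimethylpropargyl ether. Because C3 of the benzoate already carries the prenyl group, the rearrangement can only reach the carbon that becomes C4a. No angular or linear isomer problem arises.

**6 to 5.** One O–CH2 bond is cut. This is the step that tells O5 from O7. It is placed before ring B exists, when the future O5 has only a hydrogen as ring neighbour while the future O7 is wedged between the ester and the prenyl group.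

**5 to 3 and 4.** The aryl–O–C(CH3)2 bond is cut. The C4 hydroxyl of 3 is the only one not chelated to the ester and is the most acidic, so O-alkylation should go there.

**3 to 1 and 2.** The ring–CH2 bond of the prenyl group is cut. In 1 the two free ring positions are equivalent and the third is blocked by the ester, so mono-C-prenylation can give only one constitution.

## Alternatives that were turned down

**Alternative 1: ring A built by cyclobutenone–alkyne benzannulation.**
- Disconnection and key step: 3-ethoxycyclobut-2-en-1-one A2 and triisopropyl[(5-methylhex-4-en-1-yn-1-yl)oxy]silane A3 would be heated together. Electrocyclic opening of A2 to a vinylketene, [2+2] addition of A3, a second ring opening and a 6π closure would give 5-ethoxy-2-(3-methylbut-2-en-1-yl)-3-[(triisopropylsilyl)oxy]phenol A1. The alkyne carbons become C7 and C8.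
- For: the three oxygens of A1 are different by construction (free OH for O1, silyl ether on O7, ethyl ether on O5), and the prenyl group is placed without any phenoxide C-alkylation. On oxygen differentiation this is stronger than the chosen route, which relies on a steric site-selection in step 3.
- Against: the ethyl ether on O5 must become a free phenol at the end, and conditions that cleave an aryl ethyl ether would also attack the prenyl and chromene alkenes. A3 needs several steps of its own. After A1, both ring B and the benzoyl group are still missing, so the central problem of the target is untouched.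
- Comparison: the chosen route buys ring A ready-made in 1 and spends its effort on the ketone instead.

**Alternative 2: ring B by three-component borono-Mannich annulation.**
- Disconnection and key step: 2-hydroxy-4,6-bis(methoxymethoxy)-3-(3-methylbut-2-en-1-yl)benzaldehyde A5, (2-methylprop-1-en-1-yl)boronic acid A6 and a secondary amine would combine. Alkenyl transfer to the iminium carbon forms C3–C4, loss of the amine gives an ortho-quinone methide, and oxa-6π closure forms O1–C2, giving 5,7-bis(methoxymethoxy)-2,2-dimethyl-8-(3-methylbut-2-en-1-yl)-2H-chromene A4.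
- For: the conditions are mild. A4 carries the same group on O5 and O7, so no differentiation is needed, and C6 between two acetal oxygens could be lithiated and acylated directly. On that point the alternative is simpler and more conventional than an aryne.
- Against: A5 needs a prenyl group on one specific position of an aldehyde with two open ring positions and no blocking group, which is the regiochemical problem the ester of 1 solves. The annulation asks a β,β-disubstituted alkenylboronic acid to add to a hindered iminium ion deactivated by three oxygen donors. The ketone would then still need an addition and an oxidation, or an acyl transfer, in separate steps.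
- Comparison: the chosen route makes ring B by a rearrangement with only one possible outcome and makes the ketone and the O7 phenol in a single step.

**Alternative 3: ring A closed last by Dieckmann-type condensation.**
- Disconnection and key step: methyl 6-{1-[3-(methoxymethoxy)phenyl]-7-methyl-1,3-dioxooct-6-en-4-yl}-2,2-dimethyl-2H-pyran-5-carboxylate A8 would be treated with base. The central carbon of the 1,3-diketone attacks the ester (C5–C6 bond), and enolisation aromatises the new ring to {5,7-dihydroxy-2,2-dimethyl-8-(3-methylbut-2-en-1-yl)-2H-chromen-6-yl}[3-(methoxymethoxy)phenyl]methanone A7.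
- For: the closure would deliver the ketone, both flanking phenols and the full substitution pattern at once, with aromatisation as driving force. Ring A needs no protecting group and only one acetal remains to be removed. In protecting-group economy this is better than the chosen route.
- Against: A8 is a monocyclic 2H-pyran, which can open reversibly to a dienone, and it carries a tricarbonyl chain with three acidic sites. Its synthesis would be long and its handling uncertain. The condensation would compete with O-acylation and retro-Claisen cleavage.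
- Comparison: the chosen route stays with stable aromatic intermediates from a cheap phloroglucinol ester and concentrates the risk in one late, convergent step.

Key step: step 10

## Route

Remark: chromene numbering is used throughout (O1, C2, C3, C4, C4a, C5 to C8, C8a). The target has no stereocenter, so no descriptor is needed. Compounds 1, 2, 4 and 17 are taken as purchasable.

Step 1
Reactants: 1 methyl 2,4,6-trihydroxybenzoate; 2 1-bromo-3-methylbut-2-ene (prenyl bromide)
Product: 3 methyl 2,4,6-trihydroxy-3-(3-methylbut-2-en-1-yl)benzoate
Conditions: 2 (1 equiv), DBU, THF, 0 °C → rt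
Reagents that add atoms: none
Why: C-alkylation of the ambident phloroglucinol anion by the allylic bromide; the two free ring positions of 1 are equivalent and the third is blocked by the ester, so mono-prenylation gives one constitution. The chelated hydroxyls resist O-alkylation, and limiting 2 holds back a second prenylation.

Step 2
Reactants: 3 methyl 2,4,6-trihydroxy-3-(3-methylbut-2-en-1-yl)benzoate; 4 3-chloro-3-methylbut-1-yne
Product: 5 methyl 2,6-dihydroxy-4-[(2-methylbut-3-yn-2-yl)oxy]-3-(3-methylbut-2-en-1-yl)benzoate
Conditions: DBU, CuCl2·2H2O (cat.), MeCN, 0 °C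
Reagents that add atoms: none
Why: Copper-catalysed propargylic etherification of a phenol with a tertiary propargyl chloride; the C4 hydroxyl is the only one not hydrogen-bonded to the ester and the most acidic, so it should react first. The low temperature keeps the ether from rearranging early.

Step 3
Reactants: 5 methyl 2,6-dihydroxy-4-[(2-methylbut-3-yn-2-yl)oxy]-3-(3-methylbut-2-en-1-yl)benzoate
Product: 6 methyl 2-hydroxy-6-(methoxymethoxy)-4-[(2-methylbut-3-yn-2-yl)oxy]-3-(3-methylbut-2-en-1-yl)benzoate
Conditions: MOMCl (1.1 equiv), i-Pr2NEt, CH2Cl2, 0 °C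
Reagents that add atoms: chloromethyl methyl ether, COCCl
Why: O-alkylation with a chloromethyl ether (acetal formation); the C6 hydroxyl has only a ring hydrogen beside it, while the C2 hydroxyl is shielded by the prenyl group and pressed into the ester chelate, so the acetal should go on the future O5. Once one hydroxyl is capped the other is held in a strong hydrogen bond, which should stop the reaction at the mono-ether.

Step 4
Reactants: 6 methyl 2-hydroxy-6-(methoxymethoxy)-4-[(2-methylbut-3-yn-2-yl)oxy]-3-(3-methylbut-2-en-1-yl)benzoate
Product: 8 methyl 7-hydroxy-5-(methoxymethoxy)-2,2-dimethyl-8-(3-methylbut-2-en-1-yl)-2H-chromene-6-carboxylate, via allenylphenol 7 (not isolated)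
Conditions: o-xylene, 140 °C
Reagents that add atoms: none
Why: Aromatic propargyl Claisen rearrangement ([3,3]) can reach only the free ortho carbon, because the other carries the prenyl group; it forms C4–C4a and, after tautomerisation, gives 7. A [1,5]-hydrogen shift and oxa-6π electrocyclisation then close ring B at O1–C2.

Step 5
Reactants: 8 methyl 7-hydroxy-5-(methoxymethoxy)-2,2-dimethyl-8-(3-methylbut-2-en-1-yl)-2H-chromene-6-carboxylate
Product: 10 5-(methoxymethoxy)-2,2-dimethyl-8-(3-methylbut-2-en-1-yl)-2H-chromen-7-ol, via carboxylic acid 9 (not isolated)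
Conditions: KOH, EtOH/H2O, 90 °C; then 1 M HCl to pH 5, 50 °C
Reagents that add atoms: none
Why: Saponification followed by protodecarboxylation; acid 9 has oxygen on both ortho carbons and on the para carbon, so ipso protonation and loss of CO2 should occur at a pH the MOM acetal tolerates. The base stage leaves the acetal and both alkenes untouched.

Step 6
Reactants: 10 5-(methoxymethoxy)-2,2-dimethyl-8-(3-methylbut-2-en-1-yl)-2H-chromen-7-ol
Product: 11 5-(methoxymethoxy)-2,2-dimethyl-8-(3-methylbut-2-en-1-yl)-2H-chromen-7-yl propan-2-ylcarbamate
Conditions: i-PrNCO, Et3N (cat.), CH2Cl2, rt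
Reagents that add atoms: 2-isocyanatopropane (isopropyl isocyanate), CC(C)N=C=O
Why: Base-catalysed addition of the phenol to an isocyanate (carbamoylation); the N-monoalkyl carbamate serves first as ortho-directing group and later as a base-labile mask for O7.

Step 7
Reactants: 11 5-(methoxymethoxy)-2,2-dimethyl-8-(3-methylbut-2-en-1-yl)-2H-chromen-7-yl propan-2-ylcarbamate
Product: 14 5-(methoxymethoxy)-2,2-dimethyl-8-(3-methylbut-2-en-1-yl)-6-(trimethylsilyl)-2H-chromen-7-yl propan-2-ylcarbamate, via N-silyl carbamate 12 (not isolated), via N-silyl C6-silyl carbamate 13 (not isolated)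
Conditions: TBSOTf, TMEDA, Et2O, 0 °C → rt; n-BuLi, TMEDA, −78 °C; TMSCl, −78 °C → rt; aq. NH4Cl
Reagents that add atoms: chlorotrimethylsilane, C[Si](C)(C)Cl; tert-butyldimethylsilyl trifluoromethanesulfonate, CC(C)(C)[Si](C)(C)OS(=O)(=O)C(F)(F)F (its silyl group is carried only by 12 and 13)
Why: Directed ortho-metalation; after in situ N-silylation (12) the carbamate and the O5 acetal jointly direct n-BuLi to C6, the only aromatic C–H, and the chlorosilane traps the aryllithium as 13. The amine-complexed silyl triflate should not attack the acetal, and the N–Si bond is hydrolysed on work-up.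

Step 8
Reactants: 14 5-(methoxymethoxy)-2,2-dimethyl-8-(3-methylbut-2-en-1-yl)-6-(trimethylsilyl)-2H-chromen-7-yl propan-2-ylcarbamate
Product: 16 5-(methoxymethoxy)-2,2-dimethyl-8-(3-methylbut-2-en-1-yl)-6-(trimethylsilyl)-2H-chromen-7-yl trifluoromethanesulfonate, via silylphenol 15 (not isolated)
Conditions: Et2NH, DBU, MeCN, 40 °C; then PhNTf2, rt
Reagents that add atoms: N-phenylbis(trifluoromethanesulfonimide), O=S(=O)(N(c1ccccc1)S(=O)(=O)C(F)(F)F)C(F)(F)F
Why: E1cB cleavage of the N–H carbamate (isopropyl isocyanate is expelled and trapped by Et2NH) frees the phenoxide of 15, which is sulfonylated in the same flask. The elimination does not depend on access to the crowded carbonyl, and carbamate-directed silylation followed by this exchange is an established way to 3-alkoxy-2-silylaryl triflates.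

Step 9
Reactants: 17 3-hydroxybenzoic acid
Product: 19 3-(methoxymethoxy)benzoic acid, via methoxymethyl ester 18 (not isolated)
Conditions: MOMCl, i-Pr2NEt, CH2Cl2, 0 °C → rt; then LiOH, THF/MeOH/H2O, rt; 1 M HCl to pH 4, 0 °C
Reagents that add atoms: chloromethyl methyl ether, COCCl
Why: Double O-alkylation gives acetal ester 18; hydroxide then cleaves only the methoxymethyl ester. The aryl MOM ether stays and keeps the phenol from adding to the aryne in step 10.

Step 10
Reactants: 16 5-(methoxymethoxy)-2,2-dimethyl-8-(3-methylbut-2-en-1-yl)-6-(trimethylsilyl)-2H-chromen-7-yl trifluoromethanesulfonate; 19 3-(methoxymethoxy)benzoic acid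
Product: 21 {7-hydroxy-5-(methoxymethoxy)-2,2-dimethyl-8-(3-methylbut-2-en-1-yl)-2H-chromen-6-yl}[3-(methoxymethoxy)phenyl]methanone, via aryne 20 (not isolated)
Conditions: CsF, THF, 125 °C (sealed tube)
Reagents that add atoms: none
Why: Fluoride attacks silicon and triflate leaves from the neighbouring carbon, giving the C6–C7 aryne 20. The cesium carboxylate of 19 adds through oxygen to C7, the aryne carbon remote from the O5 acetal, so the negative charge develops at C6 where the σ-withdrawing oxygen on C5 stabilises it; this is the polarisation that makes 3-alkoxyarynes react at the distal carbon. The C6 carbanion then attacks the ester carbonyl through a transient four-membered alkoxide, comparable to an anionic Fries 1,3-acyl shift, which opens to the C6 ketone and the C7 phenoxide. No ring is kept and no stereocenter is formed. The closest known reaction type is the insertion of arynes into the C–O bond of carboxylic acids to give ortho-hydroxyaryl ketones; here it is applied to a fully substituted aryne. The step needs regioselectivity (oxygen to C7, acyl to C6), which the C5 oxygen should secure against the smaller steric demand of the C8 prenyl group. It also needs acyl transfer to outrun protonation of the aryl anion, which the aprotic medium, excess CsF and heat favour. The product phenoxide is chelated and flanked by the ketone and the prenyl group, so a second arylation should be slow, and an excess of the cheap acid 19 keeps the aryne from other pathways.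

Step 11
Reactants: 21 {7-hydroxy-5-(methoxymethoxy)-2,2-dimethyl-8-(3-methylbut-2-en-1-yl)-2H-chromen-6-yl}[3-(methoxymethoxy)phenyl]methanone
Product: 22 [5,7-dihydroxy-2,2-dimethyl-8-(3-methylbut-2-en-1-yl)-2H-chromen-6-yl](3-hydroxyphenyl)methanone
Conditions: HCl (1 M in MeOH), 0 °C → rt
Reagents that add atoms: none
Why: Acid-catalysed acetal exchange with methanol removes both MOM groups; the C5 ether is activated by the ortho carbonyl. Dilute acid at low temperature should spare the prenyl and chromene double bonds.

## Compound list

1 | methyl 2,4,6-trihydroxybenzoate | COC(=O)c1c(O)cc(O)cc1O | starting material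
2 | 1-bromo-3-methylbut-2-ene (prenyl bromide) | CC(C)=CCBr | starting material
3 | methyl 2,4,6-trihydroxy-3-(3-methylbut-2-en-1-yl)benzoate | COC(=O)c1c(O)cc(O)c(CC=C(C)C)c1O | intermediate
4 | 3-chloro-3-methylbut-1-yne | CC(C)(Cl)C#C | starting material
5 | methyl 2,6-dihydroxy-4-[(2-methylbut-3-yn-2-yl)oxy]-3-(3-methylbut-2-en-1-yl)benzoate | COC(=O)c1c(O)cc(OC(C)(C)C#C)c(CC=C(C)C)c1O | intermediate
6 | methyl 2-hydroxy-6-(methoxymethoxy)-4-[(2-methylbut-3-yn-2-yl)oxy]-3-(3-methylbut-2-en-1-yl)benzoate | COCOc1cc(OC(C)(C)C#C)c(CC=C(C)C)c(O)c1C(=O)OC | intermediate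
7 | methyl 2,4-dihydroxy-6-(methoxymethoxy)-5-(3-methylbuta-1,2-dien-1-yl)-3-(3-methylbut-2-en-1-yl)benzoate | COCOc1c(C=C=C(C)C)c(O)c(CC=C(C)C)c(O)c1C(=O)OC | intermediate (not isolated)
8 | methyl 7-hydroxy-5-(methoxymethoxy)-2,2-dimethyl-8-(3-methylbut-2-en-1-yl)-2H-chromene-6-carboxylate | COC(=O)c1c(O)c(CC=C(C)C)c2OC(C)(C)C=Cc2c1OCOC | intermediate
9 | 7-hydroxy-5-(methoxymethoxy)-2,2-dimethyl-8-(3-methylbut-2-en-1-yl)-2H-chromene-6-carboxylic acid | OC(=O)c1c(O)c(CC=C(C)C)c2OC(C)(C)C=Cc2c1OCOC | intermediate (not isolated)
10 | 5-(methoxymethoxy)-2,2-dimethyl-8-(3-methylbut-2-en-1-yl)-2H-chromen-7-ol | CC(C)=CCc1c(O)cc(OCOC)c2c1OC(C)(C)C=C2 | intermediate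
11 | 5-(methoxymethoxy)-2,2-dimethyl-8-(3-methylbut-2-en-1-yl)-2H-chromen-7-yl propan-2-ylcarbamate | CC(C)=CCc1c(OC(=O)NC(C)C)cc(OCOC)c2c1OC(C)(C)C=C2 | intermediate
12 | 5-(methoxymethoxy)-2,2-dimethyl-8-(3-methylbut-2-en-1-yl)-2H-chromen-7-yl [tert-butyl(dimethyl)silyl](propan-2-yl)carbamate | CC(C)=CCc1c(OC(=O)N(C(C)C)[Si](C)(C)C(C)(C)C)cc(OCOC)c2c1OC(C)(C)C=C2 | intermediate (not isolated)
13 | 5-(methoxymethoxy)-2,2-dimethyl-8-(3-methylbut-2-en-1-yl)-6-(trimethylsilyl)-2H-chromen-7-yl [tert-butyl(dimethyl)silyl](propan-2-yl)carbamate | CC(C)=CCc1c(OC(=O)N(C(C)C)[Si](C)(C)C(C)(C)C)c([Si](C)(C)C)c(OCOC)c2c1OC(C)(C)C=C2 | intermediate (not isolated)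
14 | 5-(methoxymethoxy)-2,2-dimethyl-8-(3-methylbut-2-en-1-yl)-6-(trimethylsilyl)-2H-chromen-7-yl propan-2-ylcarbamate | CC(C)=CCc1c(OC(=O)NC(C)C)c([Si](C)(C)C)c(OCOC)c2c1OC(C)(C)C=C2 | intermediate
15 | 5-(methoxymethoxy)-2,2-dimethyl-8-(3-methylbut-2-en-1-yl)-6-(trimethylsilyl)-2H-chromen-7-ol | CC(C)=CCc1c(O)c([Si](C)(C)C)c(OCOC)c2c1OC(C)(C)C=C2 | intermediate (not isolated)
16 | 5-(methoxymethoxy)-2,2-dimethyl-8-(3-methylbut-2-en-1-yl)-6-(trimethylsilyl)-2H-chromen-7-yl trifluoromethanesulfonate | CC(C)=CCc1c(OS(=O)(=O)C(F)(F)F)c([Si](C)(C)C)c(OCOC)c2c1OC(C)(C)C=C2 | intermediate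
17 | 3-hydroxybenzoic acid | O=C(O)c1cccc(O)c1 | starting material
18 | methoxymethyl 3-(methoxymethoxy)benzoate | COCOC(=O)c1cccc(OCOC)c1 | intermediate (not isolated)
19 | 3-(methoxymethoxy)benzoic acid | COCOc1cccc(C(=O)O)c1 | intermediate
20 | 6,7-didehydro-5-(methoxymethoxy)-2,2-dimethyl-8-(3-methylbut-2-en-1-yl)-2H-chromene (C6–C7 aryne) | CC(C)=CCC1=C2OC(C)(C)C=CC2=C(OCOC)C#C1 | intermediate (not isolated)
21 | {7-hydroxy-5-(methoxymethoxy)-2,2-dimethyl-8-(3-methylbut-2-en-1-yl)-2H-chromen-6-yl}[3-(methoxymethoxy)phenyl]methanone | CC(C)=CCc1c(O)c(C(=O)c2cccc(OCOC)c2)c(OCOC)c2c1OC(C)(C)C=C2 | intermediate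
22 | [5,7-dihydroxy-2,2-dimethyl-8-(3-methylbut-2-en-1-yl)-2H-chromen-6-yl](3-hydroxyphenyl)methanone | CC(C)=CCc1c(O)c(C(=O)c2cccc(O)c2)c(O)c2c1OC(C)(C)C=C2 | target

## Step count and least certain steps

Total step count: 11. Longest linear sequence: 10 steps (steps 1 to 8, 10 and 11); step 9 is a one-step branch.

**Step 10 (key step).**
- What may go wrong: the C6 aryl anion may be protonated before the acyl group migrates, leaving an O-aryl ester without the ketone. Acyl transfer to a carbanion with two ortho substituents may be slow. The aryne may be lost to an intramolecular ene-type reaction with the neighbouring prenyl group or to addition of fluoride.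
- Fallback (from 11, back at 21): the carbamate is N-silylated and lithiated at C6 as in step 7. The aryllithium is treated, in place of the chlorosilane, with N-methoxy-3-(methoxymethoxy)-N-methylbenzamide F1, made from 19 with carbonyldiimidazole and N,O-dimethylhydroxylamine hydrochloride. Aqueous work-up, which also removes the N-silyl group, should give 6-[3-(methoxymethoxy)benzoyl]-5-(methoxymethoxy)-2,2-dimethyl-8-(3-methylbut-2-en-1-yl)-2H-chromen-7-yl propan-2-ylcarbamate F2. Et2NH and DBU in MeCN then remove the carbamate and give 21.

**Step 1.**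
- What may go wrong: a second C-prenylation on the remaining ring position, or O-alkylation of the free C4 hydroxyl, because the phloroglucinol anion stays nucleophilic after the first alkylation.
- Fallback (from 1, back at 3): electrophilic prenylation of neutral 1 with 2-methylbut-3-en-2-ol and BF3·OEt2 in dioxane at rt. This Friedel–Crafts allylation goes through an allyl cation instead of a phenoxide alkylation and leads directly to 3; no new compound is made.

**Step 3.**
- What may go wrong: the acetal may be placed on the hydroxyl between the ester and the prenyl group, or on both hydroxyls, since the two differ only in their surroundings.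
- Fallback (from 5, back at 22): the other mono-ether, methyl 6-hydroxy-2-(methoxymethoxy)-4-[(2-methylbut-3-yn-2-yl)oxy]-3-(3-methylbut-2-en-1-yl)benzoate F3, need not be discarded, because C6 has an oxygenated carbon on each side. Claisen rearrangement as in step 4 gives methyl 5-hydroxy-7-(methoxymethoxy)-2,2-dimethyl-8-(3-methylbut-2-en-1-yl)-2H-chromene-6-carboxylate F4. Ester removal as in step 5 gives 7-(methoxymethoxy)-2,2-dimethyl-8-(3-methylbut-2-en-1-yl)-2H-chromen-5-ol F5. Carbamoylation gives 7-(methoxymethoxy)-2,2-dimethyl-8-(3-methylbut-2-en-1-yl)-2H-chromen-5-yl propan-2-ylcarbamate F6. Lithiation and silylation as in step 7 give 7-(methoxymethoxy)-2,2-dimethyl-8-(3-methylbut-2-en-1-yl)-6-(trimethylsilyl)-2H-chromen-5-yl propan-2-ylcarbamate F7. The exchange of step 8 gives 7-(methoxymethoxy)-2,2-dimethyl-8-(3-methylbut-2-en-1-yl)-6-(trimethylsilyl)-2H-chromen-5-yl trifluoromethanesulfonate F8. Its C5–C6 aryne should be attacked by the carboxylate of 19 at C5, remote from the O7 acetal, to give {5-hydroxy-7-(methoxymethoxy)-2,2-dimethyl-8-(3-methylbut-2-en-1-yl)-2H-chromen-6-yl}[3-(methoxymethoxy)phenyl]methanone F9. Acid as in step 11 gives 22.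

**Step 7.**
- What may go wrong: deprotonation at the benzylic and allylic CH2 of the prenyl group, which is ortho to the carbamate, instead of at C6. Carbamoyl migration to C6 (anionic Fries shift) is possible if the aryllithium warms before it is trapped.
- Fallback (from 10, back at 16): NBS in CH2Cl2 at −78 °C brominates the only free ring position to give 6-bromo-5-(methoxymethoxy)-2,2-dimethyl-8-(3-methylbut-2-en-1-yl)-2H-chromen-7-ol F10. HMDS gives {[6-bromo-5-(methoxymethoxy)-2,2-dimethyl-8-(3-methylbut-2-en-1-yl)-2H-chromen-7-yl]oxy}(trimethyl)silane F11. n-BuLi at −78 °C exchanges bromine for lithium, the silyl group migrates from O7 to C6 (retro-Brook shift) to give the lithium salt of 15, and Tf2O gives 16. This path has its own hazard of bromonium attack on the alkenes, which is why it is second choice.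

**Step 11.**
- What may go wrong: acid-catalysed addition of the C7 hydroxyl to the prenyl double bond (chroman formation), or incomplete cleavage of the unactivated MOM ether on the benzoyl ring at low temperature.
- Fallback (from 21, back at 22): an exchange without Brønsted acid. TMSOTf and 2,2'-bipyridyl in CH2Cl2 at 0 °C convert the aryl acetals, and with excess reagent the free phenol, into [5,7-bis(trimethylsilyloxy)-2,2-dimethyl-8-(3-methylbut-2-en-1-yl)-2H-chromen-6-yl][3-(trimethylsilyloxy)phenyl]methanone F12. Water then cleaves the silyl ethers to 22.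

## Further compounds

F1 | step 10 | N-methoxy-3-(methoxymethoxy)-N-methylbenzamide | CON(C)C(=O)c1cccc(OCOC)c1
F2 | step 10 | 6-[3-(methoxymethoxy)benzoyl]-5-(methoxymethoxy)-2,2-dimethyl-8-(3-methylbut-2-en-1-yl)-2H-chromen-7-yl propan-2-ylcarbamate | CC(C)=CCc1c(OC(=O)NC(C)C)c(C(=O)c2cccc(OCOC)c2)c(OCOC)c2c1OC(C)(C)C=C2
F0 | step 1 | none | none
F3 | step 3 | methyl 6-hydroxy-2-(methoxymethoxy)-4-[(2-methylbut-3-yn-2-yl)oxy]-3-(3-methylbut-2-en-1-yl)benzoate | COC(=O)c1c(O)cc(OC(C)(C)C#C)c(CC=C(C)C)c1OCOC
F4 | step 3 | methyl 5-hydroxy-7-(methoxymethoxy)-2,2-dimethyl-8-(3-methylbut-2-en-1-yl)-2H-chromene-6-carboxylate | COC(=O)c1c(OCOC)c(CC=C(C)C)c2OC(C)(C)C=Cc2c1O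
F5 | step 3 | 7-(methoxymethoxy)-2,2-dimethyl-8-(3-methylbut-2-en-1-yl)-2H-chromen-5-ol | CC(C)=CCc1c(OCOC)cc(O)c2c1OC(C)(C)C=C2
F6 | step 3 | 7-(methoxymethoxy)-2,2-dimethyl-8-(3-methylbut-2-en-1-yl)-2H-chromen-5-yl propan-2-ylcarbamate | CC(C)=CCc1c(OCOC)cc(OC(=O)NC(C)C)c2c1OC(C)(C)C=C2
F7 | step 3 | 7-(methoxymethoxy)-2,2-dimethyl-8-(3-methylbut-2-en-1-yl)-6-(trimethylsilyl)-2H-chromen-5-yl propan-2-ylcarbamate | CC(C)=CCc1c(OCOC)c([Si](C)(C)C)c(OC(=O)NC(C)C)c2c1OC(C)(C)C=C2
F8 | step 3 | 7-(methoxymethoxy)-2,2-dimethyl-8-(3-methylbut-2-en-1-yl)-6-(trimethylsilyl)-2H-chromen-5-yl trifluoromethanesulfonate | CC(C)=CCc1c(OCOC)c([Si](C)(C)C)c(OS(=O)(=O)C(F)(F)F)c2c1OC(C)(C)C=C2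
F9 | step 3 | {5-hydroxy-7-(methoxymethoxy)-2,2-dimethyl-8-(3-methylbut-2-en-1-yl)-2H-chromen-6-yl}[3-(methoxymethoxy)phenyl]methanone | CC(C)=CCc1c(OCOC)c(C(=O)c2cccc(OCOC)c2)c(O)c2c1OC(C)(C)C=C2
F10 | step 7 | 6-bromo-5-(methoxymethoxy)-2,2-dimethyl-8-(3-methylbut-2-en-1-yl)-2H-chromen-7-ol | CC(C)=CCc1c(O)c(Br)c(OCOC)c2c1OC(C)(C)C=C2
F11 | step 7 | {[6-bromo-5-(methoxymethoxy)-2,2-dimethyl-8-(3-methylbut-2-en-1-yl)-2H-chromen-7-yl]oxy}(trimethyl)silane | CC(C)=CCc1c(O[Si](C)(C)C)c(Br)c(OCOC)c2c1OC(C)(C)C=C2
F12 | step 11 | [5,7-bis(trimethylsilyloxy)-2,2-dimethyl-8-(3-methylbut-2-en-1-yl)-2H-chromen-6-yl][3-(trimethylsilyloxy)phenyl]methanone | CC(C)=CCc1c(O[Si](C)(C)C)c(C(=O)c2cccc(O[Si](C)(C)C)c2)c(O[Si](C)(C)C)c2c1OC(C)(C)C=C2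
A1 | alternative 1 | 5-ethoxy-2-(3-methylbut-2-en-1-yl)-3-[(triisopropylsilyl)oxy]phenol | CCOc1cc(O)c(CC=C(C)C)c(O[Si](C(C)C)(C(C)C)C(C)C)c1
A2 | alternative 1 | 3-ethoxycyclobut-2-en-1-one | CCOC1=CC(=O)C1
A3 | alternative 1 | triisopropyl[(5-methylhex-4-en-1-yn-1-yl)oxy]silane | CC(C)=CCC#CO[Si](C(C)C)(C(C)C)C(C)C
A4 | alternative 2 | 5,7-bis(methoxymethoxy)-2,2-dimethyl-8-(3-methylbut-2-en-1-yl)-2H-chromene | CC(C)=CCc1c(OCOC)cc(OCOC)c2c1OC(C)(C)C=C2
A5 | alternative 2 | 2-hydroxy-4,6-bis(methoxymethoxy)-3-(3-methylbut-2-en-1-yl)benzaldehyde | COCOc1cc(OCOC)c(CC=C(C)C)c(O)c1C=O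
A6 | alternative 2 | (2-methylprop-1-en-1-yl)boronic acid | CC(C)=CB(O)O
A7 | alternative 3 | {5,7-dihydroxy-2,2-dimethyl-8-(3-methylbut-2-en-1-yl)-2H-chromen-6-yl}[3-(methoxymethoxy)phenyl]methanone | CC(C)=CCc1c(O)c(C(=O)c2cccc(OCOC)c2)c(O)c2c1OC(C)(C)C=C2
A8 | alternative 3 | methyl 6-{1-[3-(methoxymethoxy)phenyl]-7-methyl-1,3-dioxooct-6-en-4-yl}-2,2-dimethyl-2H-pyran-5-carboxylate | COC(=O)C1=C(C(CC=C(C)C)C(=O)CC(=O)c2cccc(OCOC)c2)OC(C)(C)C=C1
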